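The earlier runs and the new flask were computed with made-up constants, and the scatter is random.

Target in the ash run grew by 0.00200 M min⁻¹ up to the first reading and 0.00198 M min⁻¹ up to the last, while starting material fell to 41.0%. So I took the target rate as steady and the side product rate as proportional to starting material. My decision was whether charging 0.10 M instead of 0.20 M pays, and how long to leave the flask.

| setting | ash | flask |
|---|---|---|
| starting material | 0.20 M | 0.10 M |
| gas phase | 6.8 mM (held) | 6.8 mM (held) |
| remark | run made earlier |  |
| time |  | 80 min |

ash run (percent of the starting material charged)

| time / min | target / % | starting material / % |
|---|---|---|
| 6.00 | 6.0 | 84.6 |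
| 12.0 | 11.6 | 68.3 |
| 20.0 | 20.6 | 50.9 |
| 25.0 | 24.7 | 41.0 |

(scatter of a reading: 1 percentage point)

- at the start none of the gas is dissolved
- reactions considered so far: gas phase <-> dissolved gas; starting material + dissolved gas -> target; starting material -> side product; dissolved gas -> decomposed reagent

- winter: doubling the saturation concentration of gas phase, all else as stated
- midnight: doubling the transfer coefficient of the gas phase, all else as stated

- target at 80 min, in percent of the starting material charged
- concentration of dissolved gas in solution at 40 min, in percent of saturation
- the change that raises the amount of target at 80 min, in percent of the starting material charged most ("none" if none brings more than 2 percentage points) (winter / midnight / none)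
- amount of target at 80 min, in percent of the starting material charged, after midnight

At the last ash reading, side product, read as whatever was neither target nor starting material, stood at 34.3%, and the mean level of starting material had been 0.141 M. Mean level times target over side product gave the balance level b = 0.102 M, the concentration of starting material at which target and side product form equally fast. With the target rate held steady, the target share of what reacts (the selectivity) at level A is b/(b+A).

At its mean level of 0.0500 M, the flask's share came to 67.0%. The ash charge, at 0.100 M, gives 50.4%, so the smaller charge pays. Going round again, I split the fall into two equal steps with mean levels 0.0750 M and 0.0250 M. Their shares, 57.5% and 80.2%, average 68.9%. At the ash rate, that much target takes 34.9 min, less than 80 min, so I kept the time and committed to 68.9%.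

The forecast gave 67% (61% to 72%), 65% of saturation (30% to 90%), winter as the best change, and 78% (72% to 83%) after midnight, holding that “the reaction is limited by gas transfer”.

The flask gave 64.5%, 4.4 percentage points under my figure, with 56.1% of saturation. Winter added 13 points and midnight 9.7 points, reaching 74.1%. Left ten times as long, the flask held 64.5%. At 8.00 min, with 72.7% starting material left, b gives a share of 54.0% and so 14.7% target, and the flask held 14.1%.

    gas phase ⇌ dissolved gas, rate k1*(csat - [dissolved gas]) (kL = 0.00543 s⁻¹)
    starting material + dissolved gas → target (k = 0.381 L mol⁻¹ s⁻¹)
    starting material → side product (k = 3.20 × 10⁻⁴ s⁻¹)
    dissolved gas → decomposed reagent (k = 5.39 × 10⁻⁴ s⁻¹)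

In the neighbour flask stopped at 20 min with 39.8% starting material left, b gives a share of 59.2% and so 35.6% target. The computed result is 34.2%.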